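**Remarks on the chemistry**

- Locants follow the spiro[4.5]decane numbering of the target for every intermediate: C1 carbinol, C2, C3, C4, C5 spiro, C6–C10 in ring A; Ca, Cb, Cc, Cd, Ce along the side chain from C2.
- Structures 26 (key precursor) and 27 (key product) were checked centre by centre against the target. They agree at C5, C6 and C10 (and at C1, C2 and the Ca=Cb geometry in 27), and (S)-carvone supplies C7 of 26 with the configuration drawn, so these structures need no correction.
- The corrections lie in the tactics: an alkyl triflate replaces an elimination-prone homopropargyl iodide; the alkene shift at C7 is done by a metal sequence because C7–H is cross-conjugated and not acidified by the formyl group; the allylic acetate is made only after the palladium step; the enal is masked during hydrometalation; the samarium step is run without HMPA.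
- Assumption: centres and geometries that are erased later (C5 in 9, the carbinol carbon Cb in 23–26, the enol-ether geometry in 5–8 and 31) are carried as mixtures.

## Structural features

The target is a spiro[4.5]decane in which cyclopentane ring B (C1–C5) and cyclohexane ring A (C5–C10) share the quaternary carbon C5. Five stereocentres form one cluster: C5 is flanked by the secondary carbinol C1, by C6 (3-hydroxypropyl) and by the tertiary methyl carbinol C10, and C2 carries its side chain trans to the C1 hydroxyl. The C1 oxygen lies on the C10 side of ring B, and C1, the C6 chain and the C10 oxygen share one face of ring A. C2 bears a cross-conjugated triene, C2–Ca(CH2OAc)=Cb–Cc=Cd–Ce(=CH2)–CH2CH2CH=CMe2, with Cc cis to the ring across Ca=Cb and Cc=Cd trans. C7 is the ring end of a tetrasubstituted exocyclic enal, C7=C(CH3)CHO, with the formyl group on the C6 side. The fragile groups are the dienylic acetate (ionisation by acid or zerovalent palladium, loss under base), the triene, and the enal, whose γ-deprotonation at C6 or C8 would scramble both its geometry and C6. The real difficulty is the fully substituted C5 with three stereocentres around it, the trans C1/C2 pair, and two highly substituted alkenes of fixed geometry. The key step uses the 1,4-relationship between the C1 oxygen and the Ca–CH2 oxygen together with the position of Ca=Cb, β,γ to C1: a reductively umpoled C1 (ketyl of a formyl group on C5) can add to C2 of a 2-(1-acetoxyalkyl)acrylate and expel acetate from Cb, which closes ring B, sets C1 and C2 and creates Ca=Cb in one operation.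

## Logic of the disconnections

45 ⇒ 44 ⇒ 43. No carbon bond is cut; the C=O of the enal is taken back to the allylic CH2OH and the four hydroxyls to silyl ethers. The reason is that the enal survives neither hydride reagents nor Cp2Zr(H)Cl. The gain is a last step that touches one functional group only. The demand is an oxidant that picks the allylic primary alcohol of 44 among four hydroxyls and leaves the alkene geometry alone.

43 ⇒ 42 ⇒ 41. The acetate C–O bond and the oxidation level at the Ca substituent are adjusted: CH2OAc back to CO2Me. The allylic acetate would ionise with zerovalent palladium, so it must appear after the coupling; as an ester the same carbon also deactivates Ca=Cb toward the oxidants of steps 20 and 21. The forward step is a clean 1,2-reduction of a cross-conjugated trienoate.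

41 ⇒ 35 + 38. The Cd–Ce bond is cut. This is the convergent cut: it keeps the acid- and oxidant-sensitive triene and the prenyl-type alkene out of the route until step 25 and uses the alkyne that the key step leaves behind. It demands a syn, terminal hydrometalation of the enyne and a coupling with retention on both partners.

35 ⇒ 34 ⇒ 32 ⇒ 30 ⇒ 28. The C7=C bond and the formyl oxygen are traced back to the isopropenyl group: an allylic C–H is exchanged for oxygen (30) and the alkene is moved from the CH2 terminus to C7 (32). The isopropenyl group is the only handle that 1 provides at C7. The forward demands are oxidation at CH3 and not at C7–H, and a double-bond shift that cannot be base-mediated and must deliver the formyl group cis to C6.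

28 ⇒ 27 ⇒ 26. The C1–C2 bond is cut (key step). Both carbons are electrophilic in 26, so the bond is made by electron transfer; the same event forms Ca=Cb. The gain is large: ring B, two stereocentres and a trisubstituted alkene disappear, leaving a monocyclic aldehyde. The demands are ketyl formation in preference to reduction of the acetoxy acrylate, facial control at C1 through the C10 ether, and the anti transition state for C2.

26 ⇒ 25 ⇒ 24 ⇒ 23 ⇒ 20 + 21. The Ca–Cb bond is cut; the precursor is an ynoate that is turned into an α-metallated acrylate. This gives the Z-acrylate and the leaving-group carbon in one step from two simple partners. The demand is syn hydroalumination with retention on addition to the aldehyde; the configuration at Cb is irrelevant.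

20 ⇒ 18 ⇒ 17 ⇒ 16 ⇒ 15 ⇒ 14. The alkyne–CO2Me bond, the acetal at the C10 oxygen, and the C10–O and C9–H bonds are cut in turn. The tertiary carbinol is read as the product of hydride opening of an epoxide that the C1 hydroxyl delivers to its own face of C9=C10. The gain is that C10 is set from C5 with a predictable sense. The demand is a protecting-group order in which C1–O is base-stable and oxidatively removable and C10–O is capped before the ynoate exists.

14 ⇒ 13 ⇒ 9 + 11. The C5–C4 bond is cut: the quaternary centre comes from α-alkylation of an extended aldehyde enolate. The gain is a ring with only two stereocentres. The demands are C- over O-alkylation, substitution over elimination (hence 11 and not an iodide), and attack anti to the C6 chain.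

9 ⇒ 8 ⇒ 7 ⇒ 5 ⇒ 4. The C5=C1 bond (olefination of the ketone) and the terminal C–O bond of the C6 chain (hydroboration of an allyl group) are cut. The demand is a borane that takes the allyl group and leaves the isopropenyl group, the ring alkene and the enol ether.

4 ⇒ 1 + 2, 11 ⇒ 10, 38 ⇒ 36. The C6–CH2 bond and two C–O sulfonate bonds are cut, reaching commercial materials. The alkylation of 1 must occur at the α′ position and trans to the isopropenyl group.

## Other disconnections considered

Alternative 1: The cut goes through C1–C5 and C6–C1′ (C1′ is the first carbon of the C6 chain), so ring B and the root of the C6 chain come from an intramolecular enone–dioxinone [2+2] photocycloaddition. In the forward sense, irradiation (300–350 nm) of A1, a ring-A cyclohexenone (C7 ketone, C5=C6) whose C5 carries a three-carbon tether ending in a dioxinone, should give cyclobutane A2. Opening of the dioxanone and retro-aldol cleavage of C1–C1′ (de Mayo sequence) would then release the spiro diketo acid A3.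
- In its favour: C5 is made quaternary from an sp2 carbon without any enolate alkylation; C5 and C6 are set together by the cis ring fusion; two C–C bonds form at once; C1 and C7 both emerge as ketones.
- Against it here: the face selectivity rests on the adjacent C10 centre, which must first be made enantiopure on a 4,4-disubstituted cyclohexenone. Both alkenes are electron-poor, so regiochemistry depends on the tether alone. A3 has a C6 chain one carbon short, a C1 ketone that still needs face-selective reduction, no C2 substituent, and a C7 ketone flanked by C6 that must be olefinated to a tetrasubstituted enal of defined geometry.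
- Comparison, structure: the alternative builds more skeleton in its key step and is the better plan for the quaternary centre, which in the chosen route depends on the face selectivity of step 7. It is the equal of the chosen plan in needing C10 beforehand.
- Comparison, mechanism: it needs no stoichiometric metal, a point in its favour. It gives no control over C1 and C2, which the closure 26 → 27 sets together with Ca=Cb and the alkyne handle.
- Comparison, step economy: the bare spirocycle should be reached sooner, but the C6 homologation, the C2 chain and the C7 olefination are expected to cost more than is saved.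

Alternative 2: The cut is C5–C6, made by a Claisen rearrangement that breaks O–C8. In the forward sense, heating A4, a cyclopenta-fused dihydropyran (enol ether O–C1=C5) that carries at C8 a (Z)-silyl enol ether alkenyl group (C8–C7=C6), should contract the oxygen ring to cyclohexene ring A and release the C1 ketone, giving A5.
- In its favour: the shift is concerted and suprafacial, and the two-carbon bridge allows only a boat transition state, so the C8 configuration and the enol-silane geometry should translate into C5 and C6 with a predictable relative sense. C1 arrives as a ketone and C7 as a regiodefined enol silane, a better handle for the C7 alkylidene than an isopropenyl group. C10 is already in place.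
- Against it here: A4 needs three defined elements (C8, C10, the Z enol silane) on a bicyclic enol ether that has no chiral-pool source as direct as 1. The boat transition state is strained and needs heat that a silyl dienol ether may not tolerate. After the key step the C1 reduction, the trans C2 chain and the olefination of a hindered C7 ketone all remain.
- Comparison, structure: the alternative sets C5 and C6, the two centres whose control is least certain in the chosen plan, and is the better plan on that point.
- Comparison, mechanism: a reagent-free pericyclic step is at least the equal of a samarium reduction in simplicity, but it gives nothing toward C1, C2 or the side chain.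
- Comparison, step economy: the route to A4 and the side-chain work after A5 are expected to outweigh the directness of the key step.

Alternative 3: The cut is C4–C5, made by a 1,2-shift. In the forward sense, a chiral primary ammonium salt of the cinchona family condenses with the C7 ketone of A6, an achiral quinone-monoketal dienone carrying a 1-hydroxycyclobutyl group on C5. In the iminium ion, C4 should migrate from the carbinol carbon C1 to C5 (vinylogous semipinacol shift), expanding the cyclobutane to cyclopentanone ring B and giving A7.
- In its favour: the step is catalytic and enantioselective from an achiral, easily assembled precursor. It needs no chiral pool and no sacrificial stereocentre, whereas the chosen plan carries C7 from 1 only to destroy it; this is a point on which the alternative is better. Both ketones, an enone and a masked C10 ketone are left for later work, and C6 is α to the C7 ketone.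
- Against it here: only C5 is set. C10 (methyl addition), C6 (alkylation), C1 and C2 must all be controlled relative to one quaternary centre, with no evident directing element for C10. The enantiodiscrimination must work on a hindered, cross-conjugated dienone next to a ketal. The C7 enal again has to come from a hindered ketone.
- Comparison, structure: one bond and one stereocentre, against one bond, two stereocentres and an alkene in the chosen key step.
- Comparison, mechanism: catalytic absolute stereocontrol is better than a stoichiometric chiral-pool source, and the reagent economy is better.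
- Comparison, step economy: this is the shortest access to the spiro core, which is better, but the longest and least controlled way from the core to the target.

Key step: step 18

## Steps

Step 1
Reactants: 1 (S)-carvone; 2 allyl bromide
Product: 4 trans-6-allylcarvone, via lithium dienolate 3 (not isolated)
Conditions: LiN(i-Pr)2, THF, −78 °C; then 2, −78 → −20 °C
Reagents that add atoms: none
Why: Kinetic α′-deprotonation of the enone gives the cross-conjugated lithium enolate, which is C-alkylated by the allylic bromide (enolate alkylation); the electrophile enters anti to the adjacent isopropenyl group, so the future C6 chain is trans to the C7 substituent.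

Step 2
Reactants: 4 trans-6-allylcarvone
Product: 5 methoxydiene (enol ether on the future C5)
Conditions: Ph3P(CH2OMe)Cl, KOt-Bu, THF, 0 °C → rt
Reagents that add atoms: (methoxymethyl)triphenylphosphonium chloride, [Cl-].COC[P+](c1ccccc1)(c1ccccc1)c1ccccc1
Why: Wittig methoxymethylenation of the ketone adds the future C1 as an enol ether; should the basic ylide enolise the ketone, the trans arrangement at C6/C7 is also the more stable one.

Step 3
Reactants: 5 methoxydiene
Product: 7 primary alcohol (C6 3-hydroxypropyl chain), via trialkylborane 6 (not isolated)
Conditions: disiamylborane (from BH3·SMe2 and 2-methylbut-2-ene), THF, 0 °C; then NaOH, H2O2, 0 °C → rt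
Reagents that add atoms: hydrogen peroxide, OO
Why: Hydroboration–oxidation; the bulky dialkylborane adds anti-Markovnikov to the monosubstituted allyl alkene much faster than to the 1,1-disubstituted isopropenyl group, the trisubstituted ring alkene or the fully substituted enol-ether carbon, and the oxidation retains the C–B position.

Step 4
Reactants: 7 primary alcohol
Product: 8 TBS ether
Conditions: TBSCl, imidazole, DMF, 0 °C → rt
Reagents that add atoms: tert-butyldimethylsilyl chloride, CC(C)(C)[Si](C)(C)Cl
Why: Standard silylation of a primary alcohol; the enol ether is stable to imidazole.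

Step 5
Reactants: 8 TBS ether
Product: 9 ring-A β,γ-unsaturated aldehyde (C5 epimers)
Conditions: oxalic acid, THF/H2O, 0 °C → rt
Reagents that add atoms: water, O
Why: Mild acid hydrolysis of the 1-methoxydiene with kinetic α-protonation gives the aldehyde with the C9=C10 alkene; the primary silyl ether survives, and both C5 epimers give the same enolate in step 7.

Step 6
Reactants: 10 but-3-yn-1-ol
Product: 11 but-3-yn-1-yl triflate
Conditions: Tf2O, pyridine, CH2Cl2, −78 → −20 °C; used at once
Reagents that add atoms: trifluoromethanesulfonic anhydride, O=S(=O)(OS(=O)(=O)C(F)(F)F)C(F)(F)F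
Why: O-sulfonylation of the primary alcohol; the triflate is chosen because it is substituted far faster than the corresponding iodide, which with an enolate would mainly eliminate to the enyne.

Step 7
Reactants: 9 ring-A β,γ-unsaturated aldehyde; 11 but-3-yn-1-yl triflate
Product: 13 quaternary aldehyde (butynyl on C5), via lithium dienolate 12 (not isolated)
Conditions: LiN(i-Pr)2, THF, −78 °C; then 11, −78 → −20 °C
Reagents that add atoms: none
Why: Deprotonation of the doubly activated C5–H gives the extended lithium enolate, which is alkylated at its α-carbon (deconjugative α-alkylation) to build the quaternary centre; the electrophile should approach anti to the adjacent C6 chain (1,2-induction), which puts C4 trans to that chain and the formyl group cis to it.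

Step 8
Reactants: 13 quaternary aldehyde
Product: 14 neopentyl alcohol (C1 as CH2OH)
Conditions: NaBH4, MeOH, 0 °C
Reagents that add atoms: none
Why: Hydride reduction of the aldehyde; alkyne, alkenes and silyl ether are inert.

Step 9
Reactants: 14 neopentyl alcohol
Product: 15 epoxy alcohol (C9–C10 epoxide cis to CH2OH)
Conditions: VO(acac)2 (cat.), t-BuOOH, CH2Cl2, 0 °C → rt
Reagents that add atoms: tert-butyl hydroperoxide, CC(C)(C)OO
Why: Hydroxyl-directed vanadium-catalysed epoxidation of the homoallylic alcohol: the vanadate ester delivers oxygen to the face of C9=C10 that carries the CH2OH group, which sets the C10 oxygen cis to C1; the isopropenyl group and the alkyne are not touched by this system.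

Step 10
Reactants: 15 epoxy alcohol
Product: 16 p-methoxybenzyl ether
Conditions: NaH, 4-MeOC6H4CH2Cl, Bu4NI (cat.), THF/DMF, 0 °C → rt
Reagents that add atoms: 4-methoxybenzyl chloride, COc1ccc(CCl)cc1
Why: Williamson etherification of the only hydroxyl; the ether withstands the strong bases and hydrides ahead and is removed oxidatively in step 16.

Step 11
Reactants: 16 p-methoxybenzyl ether
Product: 17 tertiary alcohol (C10 methyl carbinol)
Conditions: LiBHEt3, THF, 0 °C → rt; aq. NaOH
Reagents that add atoms: none
Why: SN2 hydride opening of the trisubstituted epoxide at the less substituted C9; the C10–O bond is not touched, so the configuration set in step 9 is kept.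

Step 12
Reactants: 17 tertiary alcohol
Product: 18 MOM ether
Conditions: MeOCH2Cl, i-Pr2NEt, NaI (cat.), 1,2-dichloroethane, 60 °C
Reagents that add atoms: chloromethyl methyl ether, COCCl
Why: Alkylation of the hindered tertiary alcohol by the reactive chloromethyl ether; the acetal keeps the C10 oxygen from adding to the ynoate and acrylate made next and later serves as the chelating group of step 18.

Step 13
Reactants: 18 MOM ether
Product: 20 methyl ynoate, via lithium acetylide 19 (not isolated)
Conditions: n-BuLi, THF, −78 °C; then ClCO2Me, −78 → −40 °C
Reagents that add atoms: methyl chloroformate, COC(=O)Cl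
Why: Deprotonation of the terminal alkyne and C-acylation of the acetylide with a chloroformate.

Step 14
Reactants: 20 methyl ynoate; 21 3-(trimethylsilyl)prop-2-ynal
Product: 23 Baylis–Hillman-type carbinol (Cb epimers), via vinylalane 22 (not isolated)
Conditions: i-Bu2AlH, N-methylmorpholine N-oxide, THF, 0 °C, 20; then 21, 0 °C → rt
Reagents that add atoms: none
Why: Conjugate syn-hydroalumination of the ynoate (vinylalumination) gives the α-alumino acrylate, which adds to the aldehyde at the α-carbon with retention, so the C3 chain ends cis to the ester (Z); the new carbinol centre forms as both epimers, which does not matter because it becomes sp2 in step 18.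

Step 15
Reactants: 23 Baylis–Hillman-type carbinol
Product: 24 acetate
Conditions: Ac2O, pyridine, DMAP (cat.), CH2Cl2, 0 °C
Reagents that add atoms: acetic anhydride, CC(=O)OC(C)=O
Why: Acylation of the secondary alcohol installs the leaving group for step 18.

Step 16
Reactants: 24 acetate
Product: 25 C1 alcohol
Conditions: DDQ, CH2Cl2/pH 7 buffer, 0 °C
Reagents that add atoms: none
Why: Oxidative cleavage of the p-methoxybenzyl ether under buffered, base-free conditions that spare silyl ether, MOM ether, acetate and alkynylsilane; base is avoided because a C1 alkoxide could add to the acetoxy acrylate.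

Step 17
Reactants: 25 C1 alcohol
Product: 26 ring-A aldehyde (key precursor)
Conditions: Dess–Martin periodinane, NaHCO3, CH2Cl2, 0 °C → rt
Reagents that add atoms: none
Why: Dess–Martin oxidation of the neopentyl primary alcohol; the aldehyde has no α-hydrogen and cannot epimerise.

Step 18
Reactants: 26 ring-A aldehyde (key precursor)
Product: 27 spiro carbinol with the C2 enynoate stub (key product)
Conditions: SmI2 (THF solution, about 2.2 equiv, added slowly), THF, −78 → −30 °C; aq. NaHCO3
Reagents that add atoms: none
Why: SmI2 transfers one electron to the non-enolisable neopentyl aldehyde, and the ketyl adds 5-exo-trig to C2, the β-carbon of the tethered acrylate, forming C1–C2 and closing ring B (closest known reaction type: samarium ketyl–olefin cyclisation onto α,β-unsaturated esters, ended here by the β-elimination known from SmI2 reactions of Baylis–Hillman acetates). A second equivalent reduces the α-ester radical to a trivalent samarium enolate, which expels acetate from Cb (E1cB) and gives Ca=Cb, so both Cb epimers converge. At C1, the samarium-bound ketyl oxygen is held by the C10 MOM oxygen in a six-membered chelate, so the new C–O bond points to the C10 side, and the bulky C2 substituent then also avoids the fully substituted C10. At C2, the usual anti arrangement of ketyl oxygen and acceptor alkene in the 5-exo transition state places the side chain trans to the C1 oxygen; a cis product would be able to lactonise, the trans one cannot. The alkene geometry follows from loss of acetate through the rotamer that keeps the small Cb hydrogen, not the alkynyl group, next to the enolate oxygen, which leaves the alkynyl group trans to the ester. The step needs ketyl formation to beat direct reduction of the acetoxy acrylate and needs the product enynoate to survive; the absence of HMPA (which also preserves the chelate), low temperature and slow addition of little more than two equivalents serve both. An allylsamarium formed by premature acetate loss should still add to the aldehyde through C2 and give the same constitution.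

Step 19
Reactants: 27 spiro carbinol (key product)
Product: 28 spiro 1,10-diol
Conditions: B-bromocatecholborane, CH2Cl2, −78 → −20 °C; aq. NaHCO3
Reagents that add atoms: none
Why: Lewis-acid cleavage of the formaldehyde acetal at low temperature (the bromomethyl ether is hydrolysed on work-up), under conditions that leave the primary silyl ether, ester, alkynylsilane and alkene alone; it is done here because the later triene and allylic acetate would not tolerate acetal cleavage.

Step 20
Reactants: 28 spiro 1,10-diol
Product: 30 2-substituted propenal at C7, via allylic alcohol 29 (not isolated)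
Conditions: SeO2 (cat.), t-BuOOH, CH2Cl2, rt; then MnO2, CH2Cl2, rt
Reagents that add atoms: tert-butyl hydroperoxide, CC(C)(C)OO (the oxygen atom is passed on through SeO2, O=[Se]=O)
Why: Allylic oxidation by ene reaction and [2,3]-shift at the methyl group of the only electron-rich alkene (the enynoate is deactivated by its ester), then MnO2 oxidation of the allylic alcohol, which leaves the non-allylic C1 and C10 hydroxyls alone.

Step 21
Reactants: 30 2-substituted propenal at C7
Product: 32 tetrasubstituted enal C7=C(CH3)CHO with CHO cis to C6, via trimethylsilyl enol ether 31 (not isolated)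
Conditions: [(Ph3P)CuH]6, Me3SiCl, THF, −40 → 0 °C; then Pd(OAc)2, MeCN, rt
Reagents that add atoms: none
Why: Copper hydride 1,4-reduction of the unhindered propenal with silyl trapping, then Saegusa–Ito oxidation; a base cannot do this shift because C7–H is cross-conjugated to the formyl group, whereas the divalent palladium enolate can lose the C7 hydrogen to give the more substituted conjugated alkene (loss of a methyl hydrogen only returns 30). The syn-elimination rotamer with CH3 beside C8H2 and the flat formyl group beside the substituted C6 leads to the required geometry, which is also expected to be the more stable one.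

Step 22
Reactants: 32 tetrasubstituted enal
Product: 34 terminal enyne triol, via silylated enynyl carbinol 33 (not isolated)
Conditions: NaBH4, CeCl3·7H2O, MeOH, −40 °C; then K2CO3, 0 °C
Reagents that add atoms: none
Why: Luche 1,2-reduction of the aldehyde (ester untouched, alkene geometry kept), then methanolysis of the alkynylsilane in the same flask; the enal is masked as its alcohol because Cp2Zr(H)Cl and i-Bu2AlH would reduce it.

Step 23
Reactants: 34 terminal enyne triol
Product: 35 tris(triethylsilyl) ether
Conditions: Et3SiOTf, 2,6-lutidine, CH2Cl2, −78 → 0 °C
Reagents that add atoms: triethylsilyl trifluoromethanesulfonate, CC[Si](CC)(CC)OS(=O)(=O)C(F)(F)F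
Why: Exhaustive silylation by the reactive silyl triflate covers the primary allylic, the hindered secondary and the tertiary hydroxyl, so that no free alcohol interferes in steps 25 to 27 and all come off together in step 28.

Step 24
Reactants: 36 6-methylhept-5-en-2-one
Product: 38 6-methylhepta-1,5-dien-2-yl triflate, via potassium enolate 37 (not isolated)
Conditions: KN(SiMe3)2, THF, −78 °C; then PhNTf2, −78 → 0 °C
Reagents that add atoms: N-phenylbis(trifluoromethanesulfonimide), O=S(=O)(N(c1ccccc1)S(=O)(=O)C(F)(F)F)C(F)(F)F
Why: Kinetic deprotonation of the methyl ketone at the methyl group and O-sulfonylation give the 1,1-disubstituted alkenyl triflate.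

Step 25
Reactants: 35 tris(triethylsilyl) ether; 38 6-methylhepta-1,5-dien-2-yl triflate
Product: 41 methyl trienoate, via dienylzirconocene chloride 39 (not isolated), via dienylzinc chloride 40 (not isolated)
Conditions: Cp2Zr(H)Cl, THF, rt; then ZnCl2, 0 °C; then 38, Pd(PPh3)4 (cat.), rt
Reagents that add atoms: none
Why: syn-Hydrozirconation of the terminal alkyne puts the metal on the terminal carbon and fixes the E geometry of Cc=Cd; transmetalation to zinc and Negishi coupling with the alkenyl triflate form Cd–Ce with retention on both partners. The coupling is run at the ester stage because an allylic acetate would ionise with zerovalent palladium.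

Step 26
Reactants: 41 methyl trienoate
Product: 42 trienyl carbinol (CH2OH on Ca)
Conditions: i-Bu2AlH, CH2Cl2, −78 °C; aq. potassium sodium tartrate
Reagents that add atoms: none
Why: 1,2-Reduction of the conjugated ester to the primary allylic alcohol at low temperature; silyl ethers and the triene are inert.

Step 27
Reactants: 42 trienyl carbinol
Product: 43 allylic acetate
Conditions: Ac2O, pyridine, DMAP (cat.), CH2Cl2, 0 °C
Reagents that add atoms: acetic anhydride, CC(=O)OC(C)=O
Why: Acetylation of the only free hydroxyl.

Step 28
Reactants: 43 allylic acetate
Product: 44 tetraol monoacetate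
Conditions: HF·pyridine, pyridine, THF, 0 °C → rt
Reagents that add atoms: none
Why: Buffered fluoride removes the three triethylsilyl ethers and the primary TBS ether; acetate, triene and the allylic alcohol tolerate these nearly neutral conditions, which avoid acyl loss or migration.

Step 29
Reactants: 44 tetraol monoacetate
Product: 45 CNP0204268.2
Conditions: MnO2, CH2Cl2, rt
Reagents that add atoms: none
Why: MnO2 oxidises only the allylic primary alcohol (the others are a saturated primary, a homoallylic secondary and a tertiary alcohol) and gives the enal without changing the alkene geometry or exposing C6 to base.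

## Compound list

1 | (S)-carvone, (5S)-2-methyl-5-(prop-1-en-2-yl)cyclohex-2-en-1-one | CC1=CC[C@@H](CC1=O)C(C)=C | starting material
2 | allyl bromide (3-bromoprop-1-ene) | C=CCBr | starting material
3 | lithium dienolate of 1 (O–Li on the carbonyl carbon, enolate C=C toward the α′ carbon) | [Li]OC1=C[C@@H](C(C)=C)CC=C1C | intermediate
4 | trans-6-allylcarvone, (5S,6R)-2-methyl-6-(prop-2-en-1-yl)-5-(prop-1-en-2-yl)cyclohex-2-en-1-one | O=C1[C@H](CC=C)[C@@H](C(C)=C)CC=C1C | intermediate
5 | methoxydiene: 4 with C=O replaced by C=CH–OMe (future C5=C1), E/Z mixture, allyl trans to isopropenyl | COC=C1[C@H](CC=C)[C@@H](C(C)=C)CC=C1C | intermediate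
6 | trialkylborane: B(3-methylbutan-2-yl)2 on the terminal carbon of the former allyl group of 5 | COC=C1[C@H](CCCB(C(C)C(C)C)C(C)C(C)C)[C@@H](C(C)=C)CC=C1C | intermediate
7 | primary alcohol: methoxydiene with a 3-hydroxypropyl chain on C6 | COC=C1[C@H](CCCO)[C@@H](C(C)=C)CC=C1C | intermediate
8 | TBS ether of 7 | COC=C1[C@H](CCCO[Si](C)(C)C(C)(C)C)[C@@H](C(C)=C)CC=C1C | intermediate
9 | 2-methyl-5-(prop-1-en-2-yl)-6-[3-(tert-butyldimethylsilyloxy)propyl]cyclohex-2-ene-1-carbaldehyde, ring substituents at C6/C7 trans, C5 epimers | O=CC1[C@H](CCCO[Si](C)(C)C(C)(C)C)[C@@H](C(C)=C)CC=C1C | intermediate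
10 | but-3-yn-1-ol | C#CCCO | starting material
11 | but-3-yn-1-yl trifluoromethanesulfonate | C#CCCOS(=O)(=O)C(F)(F)F | intermediate
12 | lithium dienolate of 9 (O–Li on C1, C1=C5 and C9=C10 double bonds) | [Li]OC=C1[C@H](CCCO[Si](C)(C)C(C)(C)C)[C@@H](C(C)=C)CC=C1C | intermediate
13 | 1-(but-3-yn-1-yl)-2-methyl-5-(prop-1-en-2-yl)-6-[3-(tert-butyldimethylsilyloxy)propyl]cyclohex-2-ene-1-carbaldehyde; butynyl trans to the C6 chain and cis to isopropenyl, CHO cis to the C6 chain | C#CCC[C@@]1(C=O)[C@H](CCCO[Si](C)(C)C(C)(C)C)[C@@H](C(C)=C)CC=C1C | intermediate
14 | primary alcohol from 13 (C5–CH2OH) | C#CCC[C@@]1(CO)[C@H](CCCO[Si](C)(C)C(C)(C)C)[C@@H](C(C)=C)CC=C1C | intermediate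
15 | epoxy alcohol: C9–C10 epoxide of 14, epoxide oxygen cis to the CH2OH group | C#CCC[C@@]1(CO)[C@H](CCCO[Si](C)(C)C(C)(C)C)[C@@H](C(C)=C)C[C@@H]2O[C@]12C | intermediate
16 | p-methoxybenzyl ether of 15 | C#CCC[C@@]1(COCc2ccc(OC)cc2)[C@H](CCCO[Si](C)(C)C(C)(C)C)[C@@H](C(C)=C)C[C@@H]2O[C@]12C | intermediate
17 | tertiary alcohol: C10 bears CH3 and OH (OH cis to the C1 carbon), C9 is CH2, C1 as CH2O-p-methoxybenzyl | C#CCC[C@@]1(COCc2ccc(OC)cc2)[C@H](CCCO[Si](C)(C)C(C)(C)C)[C@@H](C(C)=C)CC[C@]1(C)O | intermediate
18 | MOM ether of 17 at the C10 oxygen | C#CCC[C@@]1(COCc2ccc(OC)cc2)[C@H](CCCO[Si](C)(C)C(C)(C)C)[C@@H](C(C)=C)CC[C@]1(C)OCOC | intermediate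
19 | lithium acetylide of 18 | [Li]C#CCC[C@@]1(COCc2ccc(OC)cc2)[C@H](CCCO[Si](C)(C)C(C)(C)C)[C@@H](C(C)=C)CC[C@]1(C)OCOC | intermediate
20 | methyl ynoate: C5–CH2CH2–C≡C–CO2Me | COC(=O)C#CCC[C@@]1(COCc2ccc(OC)cc2)[C@H](CCCO[Si](C)(C)C(C)(C)C)[C@@H](C(C)=C)CC[C@]1(C)OCOC | intermediate
21 | 3-(trimethylsilyl)prop-2-ynal | C[Si](C)(C)C#CC=O | starting material
22 | vinylalane: diisobutylaluminium on Ca of the acrylate, C3 chain cis to CO2Me | CC(C)C[Al](CC(C)C)/C(C(=O)OC)=C/CC[C@@]1(COCc2ccc(OC)cc2)[C@H](CCCO[Si](C)(C)C(C)(C)C)[C@@H](C(C)=C)CC[C@]1(C)OCOC | intermediate
23 | Baylis–Hillman-type carbinol: Ca bears CO2Me and CH(OH)C≡C–SiMe3 (both epimers), C2=Ca with the C3 chain cis to the ester | C[Si](C)(C)C#CC(O)/C(C(=O)OC)=C/CC[C@@]1(COCc2ccc(OC)cc2)[C@H](CCCO[Si](C)(C)C(C)(C)C)[C@@H](C(C)=C)CC[C@]1(C)OCOC | intermediate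
24 | acetate of 23 | C[Si](C)(C)C#CC(OC(C)=O)/C(C(=O)OC)=C/CC[C@@]1(COCc2ccc(OC)cc2)[C@H](CCCO[Si](C)(C)C(C)(C)C)[C@@H](C(C)=C)CC[C@]1(C)OCOC | intermediate
25 | C1 alcohol: 24 without the p-methoxybenzyl group | C[Si](C)(C)C#CC(OC(C)=O)/C(C(=O)OC)=C/CC[C@@]1(CO)[C@H](CCCO[Si](C)(C)C(C)(C)C)[C@@H](C(C)=C)CC[C@]1(C)OCOC | intermediate
26 | key precursor: ring-A aldehyde with formyl on quaternary C5, Z-acrylate chain with propargylic acetate, C6 silyloxypropyl, C7 isopropenyl, C10 methyl and OMOM | C[Si](C)(C)C#CC(OC(C)=O)/C(C(=O)OC)=C/CC[C@@]1(C=O)[C@H](CCCO[Si](C)(C)C(C)(C)C)[C@@H](C(C)=C)CC[C@]1(C)OCOC | intermediate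
27 | key product: spiro[4.5]decan-1-ol with trans C2 (E)-enynoate stub, C6 silyloxypropyl, C7 isopropenyl, C10 methyl and OMOM | C[Si](C)(C)C#C/C=C(/C(=O)OC)[C@@H]1CC[C@]2([C@H](CCCO[Si](C)(C)C(C)(C)C)[C@@H](C(C)=C)CC[C@]2(C)OCOC)[C@H]1O | intermediate
28 | spiro 1,10-diol (27 without MOM) | C[Si](C)(C)C#C/C=C(/C(=O)OC)[C@@H]1CC[C@]2([C@H](CCCO[Si](C)(C)C(C)(C)C)[C@@H](C(C)=C)CC[C@]2(C)O)[C@H]1O | intermediate
29 | allylic alcohol: C7 bears C(=CH2)CH2OH | C[Si](C)(C)C#C/C=C(/C(=O)OC)[C@@H]1CC[C@]2([C@H](CCCO[Si](C)(C)C(C)(C)C)[C@@H](C(=C)CO)CC[C@]2(C)O)[C@H]1O | intermediate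
30 | 2-substituted propenal: C7 bears C(=CH2)CHO | C[Si](C)(C)C#C/C=C(/C(=O)OC)[C@@H]1CC[C@]2([C@H](CCCO[Si](C)(C)C(C)(C)C)[C@@H](C(=C)C=O)CC[C@]2(C)O)[C@H]1O | intermediate
31 | trimethylsilyl enol ether: C7 bears C(CH3)=CH–OSiMe3 (E/Z) | C[Si](C)(C)C#C/C=C(/C(=O)OC)[C@@H]1CC[C@]2([C@H](CCCO[Si](C)(C)C(C)(C)C)[C@@H](C(C)=CO[Si](C)(C)C)CC[C@]2(C)O)[C@H]1O | intermediate
32 | tetrasubstituted enal: C7=C(CH3)CHO, formyl cis to C6 | C[Si](C)(C)C#C/C=C(/C(=O)OC)[C@@H]1CC[C@]2([C@H](CCCO[Si](C)(C)C(C)(C)C)/C(=C(/C)C=O)CC[C@]2(C)O)[C@H]1O | intermediate
33 | silylated enynyl carbinol: C7=C(CH3)CH2OH, alkynylsilane intact | C[Si](C)(C)C#C/C=C(/C(=O)OC)[C@@H]1CC[C@]2([C@H](CCCO[Si](C)(C)C(C)(C)C)/C(=C(/C)CO)CC[C@]2(C)O)[C@H]1O | intermediate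
34 | terminal enyne triol (C1–OH, C10–OH, allylic CH2OH) | C#C/C=C(/C(=O)OC)[C@@H]1CC[C@]2([C@H](CCCO[Si](C)(C)C(C)(C)C)/C(=C(/C)CO)CC[C@]2(C)O)[C@H]1O | intermediate
35 | tris(triethylsilyl) ether of 34 | C#C/C=C(/C(=O)OC)[C@@H]1CC[C@]2([C@H](CCCO[Si](C)(C)C(C)(C)C)/C(=C(/C)CO[Si](CC)(CC)CC)CC[C@]2(C)O[Si](CC)(CC)CC)[C@H]1O[Si](CC)(CC)CC | intermediate
36 | 6-methylhept-5-en-2-one | CC(=O)CCC=C(C)C | starting material
37 | potassium enolate of 36 at the methyl side | [K]OC(=C)CCC=C(C)C | intermediate
38 | 6-methylhepta-1,5-dien-2-yl trifluoromethanesulfonate | C=C(CCC=C(C)C)OS(=O)(=O)C(F)(F)F | intermediate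
39 | dienylzirconocene chloride: Cp2Zr(Cl) on Cd, Cc=Cd E | Cl[Zr](C1C=CC=C1)(C1C=CC=C1)/C=C/C=C(/C(=O)OC)[C@@H]2CC[C@]3([C@H](CCCO[Si](C)(C)C(C)(C)C)/C(=C(/C)CO[Si](CC)(CC)CC)CC[C@]3(C)O[Si](CC)(CC)CC)[C@H]2O[Si](CC)(CC)CC | intermediate
40 | dienylzinc chloride: ZnCl on Cd, Cc=Cd E | Cl[Zn]/C=C/C=C(/C(=O)OC)[C@@H]1CC[C@]2([C@H](CCCO[Si](C)(C)C(C)(C)C)/C(=C(/C)CO[Si](CC)(CC)CC)CC[C@]2(C)O[Si](CC)(CC)CC)[C@H]1O[Si](CC)(CC)CC | intermediate
41 | methyl trienoate: full side-chain carbon skeleton, CO2Me on Ca | C=C(/C=C/C=C(/C(=O)OC)[C@@H]1CC[C@]2([C@H](CCCO[Si](C)(C)C(C)(C)C)/C(=C(/C)CO[Si](CC)(CC)CC)CC[C@]2(C)O[Si](CC)(CC)CC)[C@H]1O[Si](CC)(CC)CC)CCC=C(C)C | intermediate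
42 | trienyl carbinol: CH2OH on Ca | C=C(/C=C/C=C(/CO)[C@@H]1CC[C@]2([C@H](CCCO[Si](C)(C)C(C)(C)C)/C(=C(/C)CO[Si](CC)(CC)CC)CC[C@]2(C)O[Si](CC)(CC)CC)[C@H]1O[Si](CC)(CC)CC)CCC=C(C)C | intermediate
43 | allylic acetate: CH2OAc on Ca, all other oxygens silylated | C=C(/C=C/C=C(/COC(C)=O)[C@@H]1CC[C@]2([C@H](CCCO[Si](C)(C)C(C)(C)C)/C(=C(/C)CO[Si](CC)(CC)CC)CC[C@]2(C)O[Si](CC)(CC)CC)[C@H]1O[Si](CC)(CC)CC)CCC=C(C)C | intermediate
44 | tetraol monoacetate: target with CH2OH in place of CHO | C=C(/C=C/C=C(/COC(C)=O)[C@@H]1CC[C@]2([C@H](CCCO)/C(=C(/C)CO)CC[C@]2(C)O)[C@H]1O)CCC=C(C)C | intermediate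
45 | CNP0204268.2 | C=C(/C=C/C=C(/COC(C)=O)[C@@H]1CC[C@]2([C@H](CCCO)/C(=C(/C)C=O)CC[C@]2(C)O)[C@H]1O)CCC=C(C)C | target

## Step count and least certain steps

Total step count: 29. Longest linear sequence: 27 steps (1 → 45 through steps 1–5, 7–23 and 25–29); steps 6 and 24 are one-step branches.

Step 18 (key step). Most likely failure: electron transfer to the acetoxy acrylate before the aldehyde, so that acetate is lost reductively without ring closure; next, loss of chelation control at C1 or further reduction of the product enynoate. Fallback: starting from 26, the allylic acetate is converted by Pd(PPh3)4 (cat.) and InI in THF/DMF into an allylindium species that adds to the aldehyde through C2 in a polar Barbier-type allylation with a cyclic transition state, returning to the route at 27. No new compound is made on this path (F0).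

Step 7. Most likely failure: O-alkylation of the hindered extended enolate by the hard triflate, or attack on the face of the C6 chain so that the C5 configuration is eroded. Fallback: starting from 9, base-catalysed Michael addition to acrolein (catalytic KOt-Bu, t-BuOH/THF, 0 °C) forms the same C5–C4 bond with a soft acceptor and gives the dialdehyde F1. The unhindered chain aldehyde of F1 is then homologated selectively with the Ohira–Bestmann reagent (dimethyl (1-diazo-2-oxopropyl)phosphonate, K2CO3, MeOH), the neopentyl formyl group being far less reactive, and the route is rejoined at 13. The C5 configuration is to be confirmed on the rigid epoxide 15 before material is carried on.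

Step 20. Most likely failure: ene reaction at the tertiary C7–H in place of the methyl group, giving a tertiary allylic alcohol, or over-oxidation. Fallback: starting from 28, ene-type chlorination of the isopropenyl group (Ca(OCl)2, solid CO2, CH2Cl2/H2O) gives the allylic chloride F2, and oxidation with N-methylmorpholine N-oxide in MeCN converts F2 into the propenal, rejoining the route at 30.

Step 21. Most likely failure: β-hydride loss toward the methyl group (which only returns 30), poor control of the alkene geometry, or competing reduction of the enynoate by the copper hydride. Fallback: starting from 30 and passing through 31 as in the first stage of step 21, bromination with N-bromosuccinimide gives the α-bromo aldehyde F3. Dehydrobromination of F3 with Li2CO3 and LiBr in DMF under equilibrating conditions should give the more substituted conjugated enal and rejoins the route at 32. A geometric mixture can be equilibrated at 32 with a trace of iodine before step 22.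

Step 25. Most likely failure: partial reduction of the conjugated ester by excess Cp2Zr(H)Cl, protodemetalation to the simple diene, or slow coupling of the triflate. Fallback: starting from 35, hydroboration with pinacolborane (dicyclohexylborane as catalyst) gives the isolable dienyl pinacol boronate F4. Suzuki–Miyaura coupling of F4 with 38 (PdCl2(dppf), K3PO4, THF/H2O) rejoins the route at 41.

## Further compounds

F0 | step 18 | none | none
F1 | step 7 | dialdehyde: 13 with CH2CH2CHO in place of the butynyl chain | O=CCC[C@@]1(C=O)[C@H](CCCO[Si](C)(C)C(C)(C)C)[C@@H](C(C)=C)CC=C1C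
F2 | step 20 | allylic chloride: 28 with C(=CH2)CH2Cl on C7 | C[Si](C)(C)C#C/C=C(/C(=O)OC)[C@@H]1CC[C@]2([C@H](CCCO[Si](C)(C)C(C)(C)C)[C@@H](C(=C)CCl)CC[C@]2(C)O)[C@H]1O
F3 | step 21 | α-bromo aldehyde: C7 bears C(CH3)(Br)CHO (both epimers) | C[Si](C)(C)C#C/C=C(/C(=O)OC)[C@@H]1CC[C@]2([C@H](CCCO[Si](C)(C)C(C)(C)C)[C@@H](C(C)(Br)C=O)CC[C@]2(C)O)[C@H]1O
F4 | step 25 | dienyl pinacol boronate: Bpin on Cd of 35, Cc=Cd E | CC1(C)OB(/C=C/C=C(/C(=O)OC)[C@@H]2CC[C@]3([C@H](CCCO[Si](C)(C)C(C)(C)C)/C(=C(/C)CO[Si](CC)(CC)CC)CC[C@]3(C)O[Si](CC)(CC)CC)[C@H]2O[Si](CC)(CC)CC)OC1(C)C
A1 | alternative 1 | tethered dioxinone enone: 4-(methoxymethoxy)-4-methyl-3-[3-(2,2-dimethyl-4-oxo-1,3-dioxin-6-yl)propyl]cyclohex-2-en-1-one | O=C1C=C(CCCC2=CC(=O)OC(C)(C)O2)[C@@](C)(OCOC)CC1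
A2 | alternative 1 | tetracyclic photoadduct (cyclobutane fused to ring A, ring B and the dioxanone) | O=C1CC[C@](C)(OCOC)[C@]23CCC[C@@]2(OC(C)(C)OC4=O)[C@H]4[C@H]13
A3 | alternative 1 | spiro diketo acid: spiro[4.5]decane-1,7-dione with CH2CO2H on C6 and methyl and OMOM on C10 | O=C1CC[C@](C)(OCOC)[C@@]2(CCCC2=O)[C@@H]1CC(=O)O
A4 | alternative 2 | cyclopenta-fused dihydropyran (enol ether O–C1=C5) with C10 methyl and OSiMe3 and a (Z)-1,5-bis(tert-butyldimethylsilyloxy)pent-1-enyl group on C8, cis to the C10 methyl | C1CC2=C(C1)[C@@](C)(O[Si](C)(C)C)CC[C@@H](O2)/C(O[Si](C)(C)C(C)(C)C)=C/CCCO[Si](C)(C)C(C)(C)C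
A5 | alternative 2 | spiro[4.5]dec-7-en-1-one with C6 chain, C7 enol silane and C10 silyl ether | C1CC[C@]2([C@H](CCCO[Si](C)(C)C(C)(C)C)C(O[Si](C)(C)C(C)(C)C)=CC[C@]2(C)O[Si](C)(C)C)C1=O
A6 | alternative 3 | quinone-monoketal cyclobutanol: 3-(1-hydroxycyclobutyl)-4,4-(ethylenedioxy)cyclohexa-2,5-dien-1-one | OC1(CCC1)C1=CC(=O)C=CC12OCCO2
A7 | alternative 3 | spiro[4.5]dec-8-ene-1,7-dione 10-ethylene ketal | C1CC[C@]2(CC(=O)C=CC23OCCO3)C1=O
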